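**Plan**

- Retrosynthesis: after late unmasking (four aryl methyl ethers, one tert-butyl ester, and the carboxyl released from an indole-forming anilide), two bonds at the only stereocentre are cut together: the carbinol carbon to carboxyl carbon bond and the ester C–O bond to the cinnamoyl group.
- Enabling feature: that stereocentre is an α-acyloxy carboxyl carbon. It carries the cinnamoyl ester oxygen, the carboxyl carbon, H and the benzylic CH2 of ring B, which is the pattern a Passerini reaction assembles from a ring A cinnamic acid, a ring B arylacetaldehyde and a convertible aryl isocyanide.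
- Further cuts: the ring A acid is opened at the aryl–vinyl bond (Heck reaction with acrylic acid) and the aryl–bromine bond (bromination of a 2,3-dimethoxyphenylacetate); the isocyanide goes back to 2-nitrotoluene.
- Forward order: no ring of the target is built (rings A and B are bought; the only ring closed is the sacrificial indole that activates the anilide). The ring A acid and the isocyanide are made separately, joined with the aldehyde in one three-component step, then anilide to N-acylindole to acid, then global dealkylation.
- Stereochemistry: the R centre is created in the three-component step under a chiral BINOL-derived phosphoric acid and is not touched afterwards; the E alkene comes from the Heck reaction.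

Key step: step 8

The phosphoric acid enantiomer is chosen to give the R ester; the sense of induction is to be checked on small scale (chiral HPLC against the racemate from an uncatalysed run), and both enantiomers of the catalyst are equally available.

**Route**

Step 1
Reactants: 1 2,3-dimethoxyphenylacetic acid
Product: 2 tert-butyl 2-(2,3-dimethoxyphenyl)acetate
Conditions: Cl3CC(=NH)O-t-Bu (2 equiv), BF3·OEt2 (5 mol %), CH2Cl2/cyclohexane, rt
Reagents that add atoms: tert-butyl 2,2,2-trichloroacetimidate, CC(C)(C)OC(=N)C(Cl)(Cl)Cl
Why: Acid-catalysed alkylation of the carboxyl group by the trichloroacetimidate (tert-butyl ester formation through tert-butyl cation transfer) masks the acetic acid so that only one carboxyl is free later, and it leaves the aryl methyl ethers untouched.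

Step 2
Reactants: 2 tert-butyl 2-(2,3-dimethoxyphenyl)acetate
Product: 3 tert-butyl 2-(6-bromo-2,3-dimethoxyphenyl)acetate
Conditions: N-bromosuccinimide (1.05 equiv), MeCN, 0 °C to rt, dark
Reagents that add atoms: N-bromosuccinimide, O=C1CCC(=O)N1Br
Why: Electrophilic aromatic bromination goes para to the 3-methoxy group (C6), because that methoxy group lies in the ring plane and donates fully whereas the 2-methoxy group is twisted out of conjugation by its two ortho neighbours, the same site selectivity as in the bromination of 2,3-dimethoxytoluene and 2,3-dimethoxybenzaldehyde with NBS.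

Step 3
Reactants: 3 tert-butyl 2-(6-bromo-2,3-dimethoxyphenyl)acetate; 4 acrylic acid
Product: 5 (E)-3-[2-(2-tert-butoxy-2-oxoethyl)-3,4-dimethoxyphenyl]acrylic acid
Conditions: Pd(OAc)2 (5 mol %), P(o-tol)3 (10 mol %), Et3N (3 equiv), DMF, 100 °C; cold dilute acid work-up
Reagents that add atoms: none
Why: Mizoroki–Heck reaction: oxidative addition of the aryl bromide to zerovalent palladium formed in the flask, syn insertion of acrylic acid at its unsubstituted carbon and syn β-hydride elimination give the E cinnamic acid directly, with the tert-butyl ester inert to the amine base.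

Step 4
Reactants: 6 2-nitrotoluene
Product: 8 1-(2,2-dimethoxyethyl)-2-nitrobenzene, via nitro enamine 7 (not isolated)
Conditions: Me2NCH(OMe)2, DMF, 140 °C; concentrate; then HCl (1.25 M in MeOH, excess), 60 °C
Reagents that add atoms: N,N-dimethylformamide dimethyl acetal, COC(OC)N(C)C; methanol, CO
Why: Leimgruber–Batcho-type condensation of the methyl group acidified by the ortho nitro group with the formamide acetal gives enamine 7, and acid methanolysis through the iminium and oxocarbenium ions exchanges the amine for two methoxy groups (enamine to acetal transacetalisation).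

Step 5
Reactants: 8 1-(2,2-dimethoxyethyl)-2-nitrobenzene
Product: 9 2-(2,2-dimethoxyethyl)aniline
Conditions: H2 (1 atm), 10% Pd/C, MeOH, rt
Reagents that add atoms: none
Why: Catalytic hydrogenation reduces the nitro group to the amine, and the neutral medium keeps the dimethyl acetal from ionising and cyclising onto the new aniline nitrogen.

Step 6
Reactants: 9 2-(2,2-dimethoxyethyl)aniline
Product: 10 N-[2-(2,2-dimethoxyethyl)phenyl]formamide
Conditions: HCO2Ac (acetic formic anhydride, prepared beforehand), THF, 0 °C
Reagents that add atoms: acetic formic anhydride, CC(=O)OC=O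
Why: N-Formylation with the mixed anhydride takes place at the more electrophilic formyl carbonyl, and at 0 °C the acetic acid set free is too weak to open the acetal.

Step 7
Reactants: 10 N-[2-(2,2-dimethoxyethyl)phenyl]formamide
Product: 11 2-(2,2-dimethoxyethyl)phenyl isocyanide
Conditions: POCl3 (1.1 equiv), Et3N (4 equiv), THF, −40 to 0 °C
Reagents that add atoms: none
Why: Formamide dehydration: O-phosphorylation by POCl3 and amine-induced elimination give the isocyanide, the excess Et3N keeping the medium basic so that the acetal survives.

Step 8
Reactants: 5 (E)-3-[2-(2-tert-butoxy-2-oxoethyl)-3,4-dimethoxyphenyl]acrylic acid; 12 3,4-dimethoxyphenylacetaldehyde; 11 2-(2,2-dimethoxyethyl)phenyl isocyanide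
Product: 14 (R)-1-{[2-(2,2-dimethoxyethyl)phenyl]amino}-3-(3,4-dimethoxyphenyl)-1-oxopropan-2-yl (E)-3-[2-(2-tert-butoxy-2-oxoethyl)-3,4-dimethoxyphenyl]acrylate, via acyl imidate 13 (not isolated)
Conditions: 3,3'-bis(2,4,6-triisopropylphenyl)-1,1'-binaphthyl-2,2'-diyl hydrogen phosphate (10 mol %, enantiomer giving the R ester), 4 Å MS, CHCl3 (0.05 M), −20 °C; 5 (1 equiv), 11 (1.2 equiv), 12 (1.5 equiv, freshly chromatographed, added over 6 h)
Reagents that add atoms: none
Why: Proposed new method: the phosphoric acid and the carboxyl group of 5 form a hydrogen-bonded pair that also binds the carbonyl oxygen of 12, isocyanide 11 adds through carbon to the uncovered face of the aldehyde carbon, the nitrilium ion is captured by the carboxylate to give acyl imidate 13, and a Mumm-type acyl shift from the imidate oxygen to the neighbouring hydroxyl gives the α-acyloxy anilide 14. The closest known reaction type is the chiral phosphoric acid-catalysed enantioselective Passerini three-component reaction of aldehydes, carboxylic acids and isocyanides; new here are the enolisable arylacetaldehyde, the cinnamic acid and the ortho-substituted convertible aryl isocyanide as partners. No ring is closed. The one new stereocentre is controlled by the catalyst, whose 3,3'-aryl groups shield one face of the bound aldehyde during C–C bond formation, and it is not touched by the later acyl shift. The step needs facial selectivity at the aldehyde carbon, reaction of the cinnamic carboxyl only and little enolisation or uncatalysed background reaction; the tert-butyl ester on the acetic acid arm secures the chemoselectivity, the absence of any α-substituent that could bias the face leaves control entirely to the catalyst, and slow addition of 12, dilution and −20 °C in a base-free medium hold back aldol and racemic pathways.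

Step 9
Reactants: 14 the Passerini anilide
Product: 15 (R)-3-(3,4-dimethoxyphenyl)-1-(1H-indol-1-yl)-1-oxopropan-2-yl (E)-3-[2-(2-tert-butoxy-2-oxoethyl)-3,4-dimethoxyphenyl]acrylate
Conditions: (+)-camphor-10-sulfonic acid (10 mol %), quinoline (10 mol %), toluene, 5 Å MS, 80 °C
Reagents that add atoms: none
Why: Acid ionises the dimethyl acetal to an oxocarbenium ion, the anilide nitrogen closes the five-membered ring by 5-exo attack and loss of methanol aromatises it to the N-acylindole (acid-induced activation of the convertible anilide), while the quinoline-buffered acid spares the tert-butyl ester, the depside ester and the stereocentre, which has no basic pathway for epimerisation.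

Step 10
Reactants: 15 the N-acylindole
Product: 17 (R)-2-{[(E)-3-[2-(2-tert-butoxy-2-oxoethyl)-3,4-dimethoxyphenyl]acryloyl]oxy}-3-(3,4-dimethoxyphenyl)propanoic acid, via peroxy acid 16 (not isolated)
Conditions: LiOH (2 equiv), 30% H2O2 (4 equiv), THF/H2O (3:1), 0 °C; then aq. Na2SO3; then 1 M HCl to pH 3
Reagents that add atoms: hydrogen peroxide, OO
Why: Chemoselective hydroperoxide cleavage of an activated amide: the N-acylindole, whose nitrogen lone pair belongs to the aromatic ring, is attacked by the weakly basic α-effect nucleophile LiOOH much faster than the conjugated cinnamate or the tert-butyl ester, as in the peroxide hydrolysis of N-acyl oxazolidinones, sulfite then reduces peroxy acid 16, and the low basicity at 0 °C protects the stereocentre.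

Step 11
Reactants: 17 the tetramethyl tert-butyl ester acid
Product: 18 salvianolic acid D, (R)-2-{[(E)-3-[2-(carboxymethyl)-3,4-dihydroxyphenyl]acryloyl]oxy}-3-(3,4-dihydroxyphenyl)propanoic acid
Conditions: BBr3 (1 M in CH2Cl2, 10 equiv), CH2Cl2, −78 to 0 °C; then ice-water; reversed-phase chromatography without heating
Reagents that add atoms: none
Why: Lewis-acid dealkylation: BBr3 binds each aryl methyl ether oxygen and bromide removes the methyl group by SN2 attack, the tert-butyl ester ionises to the acid, and the secondary cinnamate ester, a weaker Lewis base whose alkyl carbon is neither easily ionised nor readily displaced, together with the stereocentre, should survive at low temperature and a cold aqueous quench.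

**Compound list**

1 | 2,3-dimethoxyphenylacetic acid | OC(=O)Cc1cccc(OC)c1OC | starting material
2 | tert-butyl 2-(2,3-dimethoxyphenyl)acetate | CC(C)(C)OC(=O)Cc1cccc(OC)c1OC | intermediate
3 | tert-butyl 2-(6-bromo-2,3-dimethoxyphenyl)acetate | CC(C)(C)OC(=O)Cc1c(Br)ccc(OC)c1OC | intermediate
4 | acrylic acid | C=CC(=O)O | starting material
5 | (E)-3-[2-(2-tert-butoxy-2-oxoethyl)-3,4-dimethoxyphenyl]acrylic acid | OC(=O)/C=C/c1ccc(OC)c(OC)c1CC(=O)OC(C)(C)C | intermediate
6 | 2-nitrotoluene | Cc1ccccc1[N+](=O)[O-] | starting material
7 | (E)-N,N-dimethyl-2-(2-nitrophenyl)ethenamine (nitro enamine) | CN(C)/C=C/c1ccccc1[N+](=O)[O-] | intermediate (not isolated)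
8 | 1-(2,2-dimethoxyethyl)-2-nitrobenzene | COC(OC)Cc1ccccc1[N+](=O)[O-] | intermediate
9 | 2-(2,2-dimethoxyethyl)aniline | COC(OC)Cc1ccccc1N | intermediate
10 | N-[2-(2,2-dimethoxyethyl)phenyl]formamide | COC(OC)Cc1ccccc1NC=O | intermediate
11 | 2-(2,2-dimethoxyethyl)phenyl isocyanide | COC(OC)Cc1ccccc1[N+]#[C-] | intermediate
12 | 3,4-dimethoxyphenylacetaldehyde | O=CCc1ccc(OC)c(OC)c1 | starting material
13 | acyl imidate: (R)-α-hydroxy imidate of 12 and 11, O-acylated on the imidate oxygen by the cinnamoyl group of 5 | O[C@H](Cc1ccc(OC)c(OC)c1)C(=Nc1ccccc1CC(OC)OC)OC(=O)/C=C/c1ccc(OC)c(OC)c1CC(=O)OC(C)(C)C | intermediate (not isolated)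
14 | (R)-1-{[2-(2,2-dimethoxyethyl)phenyl]amino}-3-(3,4-dimethoxyphenyl)-1-oxopropan-2-yl (E)-3-[2-(2-tert-butoxy-2-oxoethyl)-3,4-dimethoxyphenyl]acrylate | CC(C)(C)OC(=O)Cc1c(/C=C/C(=O)O[C@H](Cc2ccc(OC)c(OC)c2)C(=O)Nc2ccccc2CC(OC)OC)ccc(OC)c1OC | intermediate
15 | (R)-3-(3,4-dimethoxyphenyl)-1-(1H-indol-1-yl)-1-oxopropan-2-yl (E)-3-[2-(2-tert-butoxy-2-oxoethyl)-3,4-dimethoxyphenyl]acrylate | CC(C)(C)OC(=O)Cc1c(/C=C/C(=O)O[C@H](Cc2ccc(OC)c(OC)c2)C(=O)n2ccc3ccccc32)ccc(OC)c1OC | intermediate
16 | (R)-2-{[(E)-3-[2-(2-tert-butoxy-2-oxoethyl)-3,4-dimethoxyphenyl]acryloyl]oxy}-3-(3,4-dimethoxyphenyl)propaneperoxoic acid (present as its lithium salt) | CC(C)(C)OC(=O)Cc1c(/C=C/C(=O)O[C@H](Cc2ccc(OC)c(OC)c2)C(=O)OO)ccc(OC)c1OC | intermediate (not isolated)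
17 | (R)-2-{[(E)-3-[2-(2-tert-butoxy-2-oxoethyl)-3,4-dimethoxyphenyl]acryloyl]oxy}-3-(3,4-dimethoxyphenyl)propanoic acid | CC(C)(C)OC(=O)Cc1c(/C=C/C(=O)O[C@H](Cc2ccc(OC)c(OC)c2)C(=O)O)ccc(OC)c1OC | intermediate
18 | salvianolic acid D | O=C(O)Cc1c(/C=C/C(=O)O[C@H](Cc2ccc(O)c(O)c2)C(=O)O)ccc(O)c1O | target

**Step count and risks**

Total step count: 11. Longest linear sequence: 8 steps (6 to 18 through steps 4 to 11); the ring A branch from 1 is 7 steps.

Steps most likely to fail:

Step 8 (proposed new method). The facial selectivity may be poor, the uncatalysed three-component reaction may compete and erode the enantiomeric purity, and the arylacetaldehyde may be lost through enolisation and self-aldol condensation. A modest enantiomeric excess could first be raised by crystallisation of 14 or 15. The fallback uses known chemistry and replaces the three-component union by a stepwise esterification with a lactate from the chiral pool; it sets out from 5 and comes back to the route at 17. Commercial 3,4-dimethoxy-D-phenylalanine is diazotised (NaNO2, aqueous H2SO4, 0 °C), which exchanges NH2 for OH with retention through the α-lactone and gives (R)-3-(3,4-dimethoxyphenyl)-2-hydroxypropanoic acid F1. Carboxylate alkylation with allyl bromide and KHCO3 in DMF gives allyl (R)-3-(3,4-dimethoxyphenyl)-2-hydroxypropanoate F2. Steglich esterification of 5 with F2 (N-(3-dimethylaminopropyl)-N'-ethylcarbodiimide hydrochloride, 4-(dimethylamino)pyridine, CH2Cl2, 0 °C) gives the allyl tert-butyl diester (R)-1-(allyloxy)-3-(3,4-dimethoxyphenyl)-1-oxopropan-2-yl (E)-3-[2-(2-tert-butoxy-2-oxoethyl)-3,4-dimethoxyphenyl]acrylate F3. Pd(PPh3)4 with morpholine in THF removes the allyl group and delivers 17, after which step 11 follows unchanged.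

Step 10. Hydroperoxide may also attack the cinnamate carbonyl and cleave the depside ester, or the activated amide may epimerise through its enolate before it is cleaved. The fallback avoids hydroxide and peroxide by transferring the acyl group to an alcohol whose ester is opened by fluoride; it sets out from 15 and comes back at 17. Treatment of 15 with 2-(trimethylsilyl)ethanol, Et3N and 4-(dimethylamino)pyridine in CH2Cl2 should give the silylethyl ester (R)-3-(3,4-dimethoxyphenyl)-1-oxo-1-[2-(trimethylsilyl)ethoxy]propan-2-yl (E)-3-[2-(2-tert-butoxy-2-oxoethyl)-3,4-dimethoxyphenyl]acrylate F4. n-Bu4NF buffered with acetic acid in THF at 0 °C then fragments the silylethyl group and gives 17.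

Step 11. The depside ester may be cleaved by the boron Lewis acid or by HBr, the released tert-butyl cation may alkylate the electron-rich rings, and the ortho-hydroxyphenylacetic acid arm may lactonise if the crude acid is concentrated warm. The fallback separates the two tasks and changes the dealkylation from a boron Lewis acid to silyl iodide, a reagent type known to demethylate this kind of depside without breaking the ester; it sets out from 17 and ends at 18. Trifluoroacetic acid in CH2Cl2 at 0 °C removes the tert-butyl group first and gives the diacid (R)-2-{[(E)-3-[2-(carboxymethyl)-3,4-dimethoxyphenyl]acryloyl]oxy}-3-(3,4-dimethoxyphenyl)propanoic acid F5. Me3SiI with quinoline at 120 °C, followed by aqueous work-up, then cleaves the four methyl ethers and gives 18.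

Further compounds
F1 | step 8 | (R)-3-(3,4-dimethoxyphenyl)-2-hydroxypropanoic acid | O[C@H](Cc1ccc(OC)c(OC)c1)C(=O)O
F2 | step 8 | allyl (R)-3-(3,4-dimethoxyphenyl)-2-hydroxypropanoate | O[C@H](Cc1ccc(OC)c(OC)c1)C(=O)OCC=C
F3 | step 8 | (R)-1-(allyloxy)-3-(3,4-dimethoxyphenyl)-1-oxopropan-2-yl (E)-3-[2-(2-tert-butoxy-2-oxoethyl)-3,4-dimethoxyphenyl]acrylate | CC(C)(C)OC(=O)Cc1c(/C=C/C(=O)O[C@H](Cc2ccc(OC)c(OC)c2)C(=O)OCC=C)ccc(OC)c1OC
F4 | step 10 | (R)-3-(3,4-dimethoxyphenyl)-1-oxo-1-[2-(trimethylsilyl)ethoxy]propan-2-yl (E)-3-[2-(2-tert-butoxy-2-oxoethyl)-3,4-dimethoxyphenyl]acrylate | CC(C)(C)OC(=O)Cc1c(/C=C/C(=O)O[C@H](Cc2ccc(OC)c(OC)c2)C(=O)OCC[Si](C)(C)C)ccc(OC)c1OC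
F5 | step 11 | (R)-2-{[(E)-3-[2-(carboxymethyl)-3,4-dimethoxyphenyl]acryloyl]oxy}-3-(3,4-dimethoxyphenyl)propanoic acid | OC(=O)Cc1c(/C=C/C(=O)O[C@H](Cc2ccc(OC)c(OC)c2)C(=O)O)ccc(OC)c1OC
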